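**Plan**

1. Retrosynthesis: after removal of four benzyl ethers, the 2,4,6-trihydroxyphenyl ring on ketone C1 is treated as an acylphloroglucinol. Its six ring carbons are C1–C6 of a linear methyl 3,5,7-trioxononanoate and ketone C1 is chain C7, so the ring is opened at the bond that is C6–C1 of that chain (Claisen).
2. The trioxo ester is cut at C6–C7 into an (R)-acid chloride and the tris(silyloxy)triene of methyl 3,5-dioxohexanoate. The acid is cut at Cα–CHAr2 into a chromone-3-acetyl imide and a benzhydryl chloride, and at chromone C3–CH2 into a 3-iodochromone and a zinc ester enolate.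
3. Forward: the chromone ring is made first, then the acetic acid side chain, then the benzhydryl group, then the six-carbon extension. The phloroglucinol ring closes last, before hydrogenolysis.
4. Stereochemistry: the single stereocentre comes from auxiliary-controlled alkylation of an (R)-4-benzyloxazolidinone imide enolate. It is carried through base-free acid chloride formation and acylation and through the magnesium-templated cyclisation.

Key step: step 14

Remark on the chemistry: metal enolates, alkoxides and chelates that are formed and quenched in one flask are treated as the reactive form of a numbered compound and appear only in the Why lines; covalent intermediates of telescoped steps are numbered.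
Remark on the chemistry: compound 23 is written in its all-keto form (keto–enol tautomers are expected) and triene 21 without double-bond geometry (a mixture of isomers is expected).

**Route**

Step 1
Reactants: 1 2',4',6'-trihydroxyacetophenone
Product: 2 1-[2,4-bis(benzyloxy)-6-hydroxyphenyl]ethan-1-one
Conditions: BnBr (2.05 equiv), K2CO3, DMF, 0 °C → rt
Reagents that add atoms: benzyl bromide, BrCc1ccccc1
Why: Williamson ether synthesis in which the 4-OH and one ortho-OH are benzylated, while the remaining ortho-OH, hydrogen-bonded to the acetyl carbonyl, is the least nucleophilic and should stay free at this stoichiometry.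

Step 2
Reactants: 2 1-[2,4-bis(benzyloxy)-6-hydroxyphenyl]ethan-1-one
Product: 4 5,7-bis(benzyloxy)-3-iodo-4H-chromen-4-one, via (E)-1-[2,4-bis(benzyloxy)-6-hydroxyphenyl]-3-(dimethylamino)prop-2-en-1-one 3 (not isolated)
Conditions: Me2NCH(OMe)2, toluene, 95 °C; concentrate; I2, CHCl3, rt; aq. Na2S2O3 wash
Reagents that add atoms: N,N-dimethylformamide dimethyl acetal, COC(OC)N(C)C; iodine, II
Why: Enaminone condensation of the methyl ketone with the amide acetal, followed by iodine-induced cyclisation with loss of dimethylamine (iodocyclisation of o-hydroxyaryl enaminones), the standard entry to 5,7-dialkoxy-3-iodochromones.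

Step 3
Reactants: 4 5,7-bis(benzyloxy)-3-iodo-4H-chromen-4-one; 5 (2-tert-butoxy-2-oxoethyl)zinc chloride (commercial solution in Et2O)
Product: 6 tert-butyl 2-[5,7-bis(benzyloxy)-4-oxo-4H-chromen-3-yl]acetate
Conditions: Pd2(dba)3 (2 mol%), XPhos (8 mol%), THF, 40 °C
Reagents that add atoms: none
Why: Negishi-type cross-coupling of a Reformatsky zinc ester enolate with the vinylic C–I bond (oxidative addition, transmetalation, reductive elimination), the carbon-bound zinc enolate being non-basic and too unreactive to add to the pyrone ring.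

Step 4
Reactants: 6 tert-butyl 2-[5,7-bis(benzyloxy)-4-oxo-4H-chromen-3-yl]acetate
Product: 7 2-[5,7-bis(benzyloxy)-4-oxo-4H-chromen-3-yl]acetic acid
Conditions: TFA–CH2Cl2 (1:3), rt
Reagents that add atoms: none
Why: Acidolysis of the tert-butyl ester (E1 loss of isobutene) under conditions to which aryl benzyl ethers and the chromone are inert at room temperature.

Step 5
Reactants: 7 2-[5,7-bis(benzyloxy)-4-oxo-4H-chromen-3-yl]acetic acid; 8 (R)-4-benzyl-1,3-oxazolidin-2-one
Product: 10 (4R)-4-benzyl-3-{2-[5,7-bis(benzyloxy)-4-oxo-4H-chromen-3-yl]acetyl}-1,3-oxazolidin-2-one, via 2-[5,7-bis(benzyloxy)-4-oxo-4H-chromen-3-yl]acetic pivalic anhydride 9 (not isolated)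
Conditions: PivCl, Et3N, THF, −20 °C; then 8, LiCl, −20 °C → rt
Reagents that add atoms: pivaloyl chloride, CC(C)(C)C(Cl)=O (its acyl group is carried only by intermediate 9)
Why: N-Acylation of the oxazolidinone through the mixed pivalic anhydride under the mild LiCl/Et3N protocol (standard imide formation for Evans auxiliaries), which avoids strong base near the pyrone ring.

Step 6
Reactants: 11 4-(benzyloxy)benzaldehyde; 12 [4-(benzyloxy)phenyl]magnesium bromide (commercial solution in THF)
Product: 13 bis[4-(benzyloxy)phenyl]methanol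
Conditions: THF, 0 °C → rt; aq. NH4Cl
Reagents that add atoms: none
Why: Grignard addition of the arylmagnesium bromide to the aromatic aldehyde gives the symmetrical benzhydrol.

Step 7
Reactants: 13 bis[4-(benzyloxy)phenyl]methanol
Product: 14 1,1'-(chloromethylene)bis[4-(benzyloxy)benzene]
Conditions: SOCl2, CH2Cl2, 0 °C → rt; evaporate with toluene; used at once
Reagents that add atoms: thionyl chloride, O=S(Cl)Cl
Why: Chlorodehydroxylation through the chlorosulfite (SN1/SNi), very easy for a benzhydrol whose cation is stabilised by two p-alkoxy groups.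

Step 8
Reactants: 10 (4R)-4-benzyl-3-{2-[5,7-bis(benzyloxy)-4-oxo-4H-chromen-3-yl]acetyl}-1,3-oxazolidin-2-one; 14 1,1'-(chloromethylene)bis[4-(benzyloxy)benzene]
Product: 15 (4R)-4-benzyl-3-{(2R)-2-[5,7-bis(benzyloxy)-4-oxo-4H-chromen-3-yl]-3,3-bis[4-(benzyloxy)phenyl]propanoyl}-1,3-oxazolidin-2-one
Conditions: NaHMDS (1.05 equiv), THF, −78 °C; then 14, −78 → −30 °C; AcOH quench
Reagents that add atoms: none
Why: Evans asymmetric alkylation, in which NaHMDS gives the chelated (Z)-sodium enolate, the C4 benzyl group of the (R)-auxiliary blocks one face and Cα attacks the readily ionised benzhydryl chloride from the opposite face, which corresponds to (2R) because the chromonyl group outranks the incoming benzhydryl group.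

Step 9
Reactants: 15 (4R)-4-benzyl-3-{(2R)-2-[5,7-bis(benzyloxy)-4-oxo-4H-chromen-3-yl]-3,3-bis[4-(benzyloxy)phenyl]propanoyl}-1,3-oxazolidin-2-one
Product: 16 (2R)-2-[5,7-bis(benzyloxy)-4-oxo-4H-chromen-3-yl]-3,3-bis[4-(benzyloxy)phenyl]propanoic acid
Conditions: LiOH, 30% H2O2, THF–H2O (3:1), 0 °C; Na2SO3; 1 M HCl to pH 3
Reagents that add atoms: hydrogen peroxide, OO (as lithium hydroperoxide; supplies the carboxyl OH oxygen)
Why: Hydroperoxide-mediated hydrolysis of the N-acyl oxazolidinone, in which the α-effect nucleophile LiOOH attacks the exocyclic carbonyl selectively even in hindered imides and is too weakly basic at 0 °C to enolise the shielded C2–H, sulfite then reducing the peracid to the acid.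

Step 10
Reactants: 17 methyl acetoacetate; 18 N-methoxy-N-methylacetamide
Product: 19 methyl 3,5-dioxohexanoate
Conditions: NaH, THF, 0 °C; n-BuLi, 0 °C; then 18, −78 → 0 °C; aq. HCl
Reagents that add atoms: none
Why: γ-Acylation of the acetoacetate dianion with a Weinreb amide, whose chelated tetrahedral adduct prevents over-addition and collapses to the 1,3-diketone only on acidic quench.

Step 11
Reactants: 19 methyl 3,5-dioxohexanoate
Product: 21 1-methoxy-1,3,5-tris(trimethylsilyloxy)hexa-1,3,5-triene, via methyl 3,5-bis(trimethylsilyloxy)hexa-2,4-dienoate 20 (not isolated)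
Conditions: TMSCl, Et3N, Et2O, rt; filter, concentrate; then LDA, THF, −78 °C; TMSCl, −78 → 0 °C; pentane extraction, used crude
Reagents that add atoms: chlorotrimethylsilane, C[Si](C)(C)Cl
Why: Double O-silylation of the β,δ-diketo ester with TMSCl/Et3N, then ε-deprotonation of the dienoate with LDA and O-silylation of the extended ester enolate, the established preparation of silyl polyenol ethers that act as β-tricarbonyl trianion equivalents.

Step 12
Reactants: 16 (2R)-2-[5,7-bis(benzyloxy)-4-oxo-4H-chromen-3-yl]-3,3-bis[4-(benzyloxy)phenyl]propanoic acid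
Product: 22 (2R)-2-[5,7-bis(benzyloxy)-4-oxo-4H-chromen-3-yl]-3,3-bis[4-(benzyloxy)phenyl]propanoyl chloride
Conditions: (COCl)2, DMF (cat.), CH2Cl2, 0 °C → rt; evaporate; used at once
Reagents that add atoms: oxalyl chloride, O=C(Cl)C(Cl)=O
Why: Acid chloride formation with oxalyl chloride and catalytic DMF (Vilsmeier-type activation) in the absence of amine base, so that no ketene can form and the α-stereocentre should be retained.

Step 13
Reactants: 22 (2R)-2-[5,7-bis(benzyloxy)-4-oxo-4H-chromen-3-yl]-3,3-bis[4-(benzyloxy)phenyl]propanoyl chloride; 21 1-methoxy-1,3,5-tris(trimethylsilyloxy)hexa-1,3,5-triene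
Product: 23 methyl (8R)-8-[5,7-bis(benzyloxy)-4-oxo-4H-chromen-3-yl]-9,9-bis[4-(benzyloxy)phenyl]-3,5,7-trioxononanoate
Conditions: CH2Cl2, −78 → 20 °C, no Lewis acid; then 0.1 M HCl–THF, 0 °C
Reagents that add atoms: none
Why: Vinylogous Mukaiyama-type C-acylation of the silyl polyenol ether at its terminal carbon C6 by the acid chloride (known for 1,3-bis- and 1,3,5-tris(silyloxy) polyenes), run without base or Lewis acid so that C2–H is not enolised and the chromone is not turned into a benzopyrylium ion that the triene could attack, mild acid then hydrolysing the remaining silyl enol ethers.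

Step 14
Reactants: 23 methyl (8R)-8-[5,7-bis(benzyloxy)-4-oxo-4H-chromen-3-yl]-9,9-bis[4-(benzyloxy)phenyl]-3,5,7-trioxononanoate
Product: 25 (2R)-2-[5,7-bis(benzyloxy)-4-oxo-4H-chromen-3-yl]-3,3-bis[4-(benzyloxy)phenyl]-1-(2,4,6-trihydroxyphenyl)propan-1-one, via 2-{(2R)-2-[5,7-bis(benzyloxy)-4-oxo-4H-chromen-3-yl]-3,3-bis[4-(benzyloxy)phenyl]propanoyl}cyclohexane-1,3,5-trione 24 (not isolated)
Conditions: Mg(OMe)2 (4 equiv), MeOH–THF, 0 → 40 °C; then cold 1 M HCl to pH 3
Reagents that add atoms: none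
Why: Magnesium methoxide deprotonates the C2, C4 and C6 methylenes and holds the 3-, 5- and 7-carbonyl oxygens in a chelated polyenolate in which C6 attacks the ester carbonyl C1, and loss of methoxide gives the 2-acylcyclohexane-1,3,5-trione 24, which enolises to the aromatic ring of 25. The closest known reaction type is the magnesium-mediated biomimetic Claisen (Dieckmann-type) cyclisation of 3,5,7-trioxo esters to acylphloroglucinols, the laboratory counterpart of chalcone-type polyketide folding. The one new ring is closed by a 6-exo-trig acyl substitution that forms the C6–C1 bond. No stereocentre is created, and the one at C8 should survive because the 7-carbonyl is enolised towards the far more acidic C6 and held there by magnesium, so the hindered C8–H is not removed. The step needs Claisen folding instead of aldol attack of C2 on the C7 ketone or O-lactonisation to a pyranone, which the magnesium template and the shielding of C7 by the two bulky C8 substituents should secure. It also needs an intact chromone, secured by the low concentration of free methoxide (the substrate is the stronger acid) and by the reversibility of methoxide addition at the pyrone C2, which the acidic work-up undoes.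

Step 15
Reactants: 25 (2R)-2-[5,7-bis(benzyloxy)-4-oxo-4H-chromen-3-yl]-3,3-bis[4-(benzyloxy)phenyl]-1-(2,4,6-trihydroxyphenyl)propan-1-one
Product: 26 (2R)-2-(5,7-dihydroxy-4-oxo-4H-chromen-3-yl)-3,3-bis(4-hydroxyphenyl)-1-(2,4,6-trihydroxyphenyl)propan-1-one (CNP0106875.1)
Conditions: H2 (1 atm), 10% Pd/C, EtOAc–MeOH (1:1), rt; stopped after uptake of four equivalents
Reagents that add atoms: none
Why: Catalytic hydrogenolysis of the four aryl benzyl ethers under neutral conditions, which should leave the configuration untouched and, when stopped at four equivalents of hydrogen, the trisubstituted vinylogous-ester C2=C3 bond of the chromone and the aryl ketone unreduced.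

**Compound list**

1 | 2',4',6'-trihydroxyacetophenone | CC(=O)c1c(O)cc(O)cc1O | starting material
2 | 1-[2,4-bis(benzyloxy)-6-hydroxyphenyl]ethan-1-one | CC(=O)c1c(O)cc(OCc2ccccc2)cc1OCc1ccccc1 | intermediate
3 | (E)-1-[2,4-bis(benzyloxy)-6-hydroxyphenyl]-3-(dimethylamino)prop-2-en-1-one | CN(C)/C=C/C(=O)c1c(O)cc(OCc2ccccc2)cc1OCc1ccccc1 | intermediate (not isolated)
4 | 5,7-bis(benzyloxy)-3-iodo-4H-chromen-4-one | O=c1c(I)coc2cc(OCc3ccccc3)cc(OCc3ccccc3)c12 | intermediate
5 | (2-tert-butoxy-2-oxoethyl)zinc chloride | CC(C)(C)OC(=O)C[Zn]Cl | starting material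
6 | tert-butyl 2-[5,7-bis(benzyloxy)-4-oxo-4H-chromen-3-yl]acetate | CC(C)(C)OC(=O)Cc1coc2cc(OCc3ccccc3)cc(OCc3ccccc3)c2c1=O | intermediate
7 | 2-[5,7-bis(benzyloxy)-4-oxo-4H-chromen-3-yl]acetic acid | OC(=O)Cc1coc2cc(OCc3ccccc3)cc(OCc3ccccc3)c2c1=O | intermediate
8 | (R)-4-benzyl-1,3-oxazolidin-2-one | O=C1N[C@H](Cc2ccccc2)CO1 | starting material
9 | 2-[5,7-bis(benzyloxy)-4-oxo-4H-chromen-3-yl]acetic pivalic anhydride | CC(C)(C)C(=O)OC(=O)Cc1coc2cc(OCc3ccccc3)cc(OCc3ccccc3)c2c1=O | intermediate (not isolated)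
10 | (4R)-4-benzyl-3-{2-[5,7-bis(benzyloxy)-4-oxo-4H-chromen-3-yl]acetyl}-1,3-oxazolidin-2-one | O=C(Cc1coc2cc(OCc3ccccc3)cc(OCc3ccccc3)c2c1=O)N1C(=O)OC[C@H]1Cc1ccccc1 | intermediate
11 | 4-(benzyloxy)benzaldehyde | O=Cc1ccc(OCc2ccccc2)cc1 | starting material
12 | [4-(benzyloxy)phenyl]magnesium bromide | Br[Mg]c1ccc(OCc2ccccc2)cc1 | starting material
13 | bis[4-(benzyloxy)phenyl]methanol | OC(c1ccc(OCc2ccccc2)cc1)c1ccc(OCc2ccccc2)cc1 | intermediate
14 | 1,1'-(chloromethylene)bis[4-(benzyloxy)benzene] | ClC(c1ccc(OCc2ccccc2)cc1)c1ccc(OCc2ccccc2)cc1 | intermediate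
15 | (4R)-4-benzyl-3-{(2R)-2-[5,7-bis(benzyloxy)-4-oxo-4H-chromen-3-yl]-3,3-bis[4-(benzyloxy)phenyl]propanoyl}-1,3-oxazolidin-2-one | O=C([C@@H](c1coc2cc(OCc3ccccc3)cc(OCc3ccccc3)c2c1=O)C(c1ccc(OCc2ccccc2)cc1)c1ccc(OCc2ccccc2)cc1)N1C(=O)OC[C@H]1Cc1ccccc1 | intermediate
16 | (2R)-2-[5,7-bis(benzyloxy)-4-oxo-4H-chromen-3-yl]-3,3-bis[4-(benzyloxy)phenyl]propanoic acid | OC(=O)[C@@H](c1coc2cc(OCc3ccccc3)cc(OCc3ccccc3)c2c1=O)C(c1ccc(OCc2ccccc2)cc1)c1ccc(OCc2ccccc2)cc1 | intermediate
17 | methyl acetoacetate | COC(=O)CC(C)=O | starting material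
18 | N-methoxy-N-methylacetamide | CON(C)C(C)=O | starting material
19 | methyl 3,5-dioxohexanoate | COC(=O)CC(=O)CC(C)=O | intermediate
20 | methyl 3,5-bis(trimethylsilyloxy)hexa-2,4-dienoate | COC(=O)C=C(O[Si](C)(C)C)C=C(C)O[Si](C)(C)C | intermediate (not isolated)
21 | 1-methoxy-1,3,5-tris(trimethylsilyloxy)hexa-1,3,5-triene | COC(O[Si](C)(C)C)=CC(O[Si](C)(C)C)=CC(=C)O[Si](C)(C)C | intermediate
22 | (2R)-2-[5,7-bis(benzyloxy)-4-oxo-4H-chromen-3-yl]-3,3-bis[4-(benzyloxy)phenyl]propanoyl chloride | ClC(=O)[C@@H](c1coc2cc(OCc3ccccc3)cc(OCc3ccccc3)c2c1=O)C(c1ccc(OCc2ccccc2)cc1)c1ccc(OCc2ccccc2)cc1 | intermediate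
23 | methyl (8R)-8-[5,7-bis(benzyloxy)-4-oxo-4H-chromen-3-yl]-9,9-bis[4-(benzyloxy)phenyl]-3,5,7-trioxononanoate | COC(=O)CC(=O)CC(=O)CC(=O)[C@@H](c1coc2cc(OCc3ccccc3)cc(OCc3ccccc3)c2c1=O)C(c1ccc(OCc2ccccc2)cc1)c1ccc(OCc2ccccc2)cc1 | intermediate
24 | 2-{(2R)-2-[5,7-bis(benzyloxy)-4-oxo-4H-chromen-3-yl]-3,3-bis[4-(benzyloxy)phenyl]propanoyl}cyclohexane-1,3,5-trione | O=C1CC(=O)C(C(=O)[C@@H](c2coc3cc(OCc4ccccc4)cc(OCc4ccccc4)c3c2=O)C(c2ccc(OCc3ccccc3)cc2)c2ccc(OCc3ccccc3)cc2)C(=O)C1 | intermediate (not isolated)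
25 | (2R)-2-[5,7-bis(benzyloxy)-4-oxo-4H-chromen-3-yl]-3,3-bis[4-(benzyloxy)phenyl]-1-(2,4,6-trihydroxyphenyl)propan-1-one | O=C(c1c(O)cc(O)cc1O)[C@@H](c1coc2cc(OCc3ccccc3)cc(OCc3ccccc3)c2c1=O)C(c1ccc(OCc2ccccc2)cc1)c1ccc(OCc2ccccc2)cc1 | intermediate
26 | (2R)-2-(5,7-dihydroxy-4-oxo-4H-chromen-3-yl)-3,3-bis(4-hydroxyphenyl)-1-(2,4,6-trihydroxyphenyl)propan-1-one | O=C(c1c(O)cc(O)cc1O)[C@@H](c1coc2cc(O)cc(O)c2c1=O)C(c1ccc(O)cc1)c1ccc(O)cc1 | target

**Step count and risks**

Total step count: 15. Longest linear sequence: 11 steps (1, 2, 3, 4, 5, 8, 9, 12, 13, 14, 15).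

Steps most likely to fail:

Step 14. The chain may fold in the aldol mode (C2 onto the C7 ketone, leading to a resorcylate) or lactonise through oxygen to a pyranone instead of closing by Claisen attack. Methoxide may add to the pyrone C2 and cleave the ring irreversibly, or the base may slowly epimerise C8. The fallback sets out from 22 and forges the aryl–carbonyl bond directly, giving up the biomimetic ring construction. Friedel–Crafts acylation of commercial 1,3,5-tris(benzyloxy)benzene with 22 (SnCl4, CH2Cl2, −40 → 0 °C) should give (2R)-2-[5,7-bis(benzyloxy)-4-oxo-4H-chromen-3-yl]-3,3-bis[4-(benzyloxy)phenyl]-1-[2,4,6-tris(benzyloxy)phenyl]propan-1-one F1. Benzyl ethers lost to the Lewis acid would not matter, because hydrogenolysis under the conditions of step 15 removes all of them and returns to the route at 26.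

Step 13. Acylation by the hindered acid chloride without a Lewis acid may be too slow. Hydrolytic desilylation of the triene, reaction at its internal carbons or oxygen atoms, or HCl-promoted epimerisation through reversible participation of the pyrone carbonyl oxygen (an acyloxybenzopyrylium species) could then take over. The fallback sets out from 22 and builds the chain by soft enolisation instead of a silyl polyenol ether.
- Allyl 4-(2,2-dimethyl-4-oxo-4H-1,3-dioxin-6-yl)-3-oxobutanoate F2 is made in one step from the lithium dienolate of 2,2,6-trimethyl-4H-1,3-dioxin-4-one and allyl malonyl chloride.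
- F2 is C-acylated at its keto-ester methylene with 22 (MgCl2, pyridine, CH2Cl2, 0 °C) to give allyl (4R)-4-[5,7-bis(benzyloxy)-4-oxo-4H-chromen-3-yl]-5,5-bis[4-(benzyloxy)phenyl]-2-[(2,2-dimethyl-4-oxo-4H-1,3-dioxin-6-yl)acetyl]-3-oxopentanoate F3.
- Pd(PPh3)4 and morpholine remove the allyl ester with decarboxylation to 6-{(5R)-5-[5,7-bis(benzyloxy)-4-oxo-4H-chromen-3-yl]-6,6-bis[4-(benzyloxy)phenyl]-2,4-dioxohexyl}-2,2-dimethyl-4H-1,3-dioxin-4-one F4.
- Heating F4 in toluene–MeOH (100 °C) releases acetone and an acylketene, which methanol traps, and the route is rejoined at 23.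

Step 9. Hydrolysis of the very hindered imide may be slow, so that endocyclic carbamate cleavage, hydroperoxide attack at the pyrone C2 (epoxidation or ring opening) or partial epimerisation compete. The fallback sets out from 6 and replaces auxiliary control by resolution, so that steps 4, 5, 8 and 9 are not needed.
- The lithium enolate of 6 (LiHMDS, THF, −78 °C) is alkylated with 14 to give tert-butyl (2RS)-2-[5,7-bis(benzyloxy)-4-oxo-4H-chromen-3-yl]-3,3-bis[4-(benzyloxy)phenyl]propanoate F5.
- TFA–CH2Cl2 gives (2RS)-2-[5,7-bis(benzyloxy)-4-oxo-4H-chromen-3-yl]-3,3-bis[4-(benzyloxy)phenyl]propanoic acid F6.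
- Classical resolution by crystallisation gives 1-phenylethylammonium (2R)-2-[5,7-bis(benzyloxy)-4-oxo-4H-chromen-3-yl]-3,3-bis[4-(benzyloxy)phenyl]propanoate F7. The amine is taken as the enantiomer whose salt with the (2R)-acid proves the less soluble, and the configuration is to be secured by X-ray analysis of the salt.
- Acidification of F7 returns to the route at 16.

**Further compounds**

F1 | step 14 | (2R)-2-[5,7-bis(benzyloxy)-4-oxo-4H-chromen-3-yl]-3,3-bis[4-(benzyloxy)phenyl]-1-[2,4,6-tris(benzyloxy)phenyl]propan-1-one | O=C(c1c(OCc2ccccc2)cc(OCc2ccccc2)cc1OCc1ccccc1)[C@@H](c1coc2cc(OCc3ccccc3)cc(OCc3ccccc3)c2c1=O)C(c1ccc(OCc2ccccc2)cc1)c1ccc(OCc2ccccc2)cc1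
F2 | step 13 | allyl 4-(2,2-dimethyl-4-oxo-4H-1,3-dioxin-6-yl)-3-oxobutanoate | C=CCOC(=O)CC(=O)CC1=CC(=O)OC(C)(C)O1
F3 | step 13 | allyl (4R)-4-[5,7-bis(benzyloxy)-4-oxo-4H-chromen-3-yl]-5,5-bis[4-(benzyloxy)phenyl]-2-[(2,2-dimethyl-4-oxo-4H-1,3-dioxin-6-yl)acetyl]-3-oxopentanoate | C=CCOC(=O)C(C(=O)CC1=CC(=O)OC(C)(C)O1)C(=O)[C@@H](c1coc2cc(OCc3ccccc3)cc(OCc3ccccc3)c2c1=O)C(c1ccc(OCc2ccccc2)cc1)c1ccc(OCc2ccccc2)cc1
F4 | step 13 | 6-{(5R)-5-[5,7-bis(benzyloxy)-4-oxo-4H-chromen-3-yl]-6,6-bis[4-(benzyloxy)phenyl]-2,4-dioxohexyl}-2,2-dimethyl-4H-1,3-dioxin-4-one | CC1(C)OC(=O)C=C(CC(=O)CC(=O)[C@@H](c2coc3cc(OCc4ccccc4)cc(OCc4ccccc4)c3c2=O)C(c2ccc(OCc3ccccc3)cc2)c2ccc(OCc3ccccc3)cc2)O1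
F5 | step 9 | tert-butyl (2RS)-2-[5,7-bis(benzyloxy)-4-oxo-4H-chromen-3-yl]-3,3-bis[4-(benzyloxy)phenyl]propanoate | CC(C)(C)OC(=O)C(c1coc2cc(OCc3ccccc3)cc(OCc3ccccc3)c2c1=O)C(c1ccc(OCc2ccccc2)cc1)c1ccc(OCc2ccccc2)cc1
F6 | step 9 | (2RS)-2-[5,7-bis(benzyloxy)-4-oxo-4H-chromen-3-yl]-3,3-bis[4-(benzyloxy)phenyl]propanoic acid | OC(=O)C(c1coc2cc(OCc3ccccc3)cc(OCc3ccccc3)c2c1=O)C(c1ccc(OCc2ccccc2)cc1)c1ccc(OCc2ccccc2)cc1
F7 | step 9 | 1-phenylethylammonium (2R)-2-[5,7-bis(benzyloxy)-4-oxo-4H-chromen-3-yl]-3,3-bis[4-(benzyloxy)phenyl]propanoate (the structure does not show the hand of the amine) | CC([NH3+])c1ccccc1.[O-]C(=O)[C@@H](c1coc2cc(OCc3ccccc3)cc(OCc3ccccc3)c2c1=O)C(c1ccc(OCc2ccccc2)cc1)c1ccc(OCc2ccccc2)cc1
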